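All runs come from a simulation for substances that don't exist.

At 20 h I must read X in a flask charged with 1.5 M of Z. The steps thought possible are E to D, Z + D + L giving L + X, Z to Q and back, and two L going to J.

in all of them: E 200 mM (held); L 75 mM
- ochre: Z 0.75 M; run made earlier
- red: Z 1.1 M; run made earlier
- flask: Z 1.5 M; time 20 h

| run | time / h | X / % | Z / % |
|---|---|---|---|
| ochre | 1.33 | 15 | 51 |
| ochre | 4.00 | 27 | 29 |
| ochre | 8.00 | 31 | 25 |
| ochre | 10.0 | 31 | 23 |
| ochre | 15.0 | 38 | 24 |
| ochre | 20.0 | 37 | 22 |
| red | 1.33 | 18 | 52 |
| red | 4.00 | 30 | 28 |
| red | 8.00 | 31 | 24 |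
| red | 10.0 | 31 | 25 |
| red | 15.0 | 36 | 23 |
| red | 20.0 | 41 | 22 |

(readings scatter by 1.5 percentage points)

- at the start none of D is dissolved
- steps thought possible: E <-> D; Z + D + L -> L + X; Z <-> Q; 2 L -> J

- dawn: doubling the transfer coefficient of E, all else as stated
- noon: doubling the saturation concentration of E, all else as stated
- autumn: doubling the amount of L, all else as stated

1. the X standing at 20 h, as a percentage of the Z charged
2. the change that raises the amount of X at 20 h, in percent of the Z charged most ("none" if none brings more than 2 percentage points) (dawn / noon / autumn / none)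
3. amount of X at 20 h, in percent of the Z charged, after noon

Ochre and red agree within their scatter, so I use their means as fractions of the charge. X starts steeply, at 0.165 by 1.33 h, a slope of 0.124 h⁻¹. It crosses Z near 4.00 h, where both read 0.285. Then comes the knee. X reads 0.310 at 8.00 h and 0.390 at 20.0 h, so the late slope is 0.00667 h⁻¹, far less than the start. No level shows yet.

After the knee Z is a steady share of what is unconverted: 0.355, then 0.361. I take that pool to decay pseudo-first-order in L, and L to be lost at a rate set by its own square. I divide one rate by the other and time drops out. With D and that share held, each e-fold lost by L takes a fixed amount off the logarithm of the pool. Late, by that square law, I expect L to fall as one over time. So this yield per e-fold reads 0.134 from the means of ochre and red, roughly, given the scatter.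

I commit to 0.390 for the flask. I expect noon to double D and so the logarithm of the pool, giving 0.628. I expect autumn to add ln(2) e-folds, giving 0.444. Ochre and red, with different charges of Z, read alike, so I expect dawn to stay under 2 percentage points.

The forecast says 39%, noon and 59%, my noon figure being higher: “Noon doubles D and hence the whole integrated rate”.

The flask gives 38.6%. Noon is best, reaching 60.9%, with 22 points gained, against 8.2 points for autumn and 0.4 points for dawn.

    E ⇌ D, rate k1*(csat - [D]) (kL = 0.0100 s⁻¹)
    Z + D + L → L + X (k = 0.00480 M⁻² s⁻¹)
    Z ⇌ Q (K = 1.70, k = 1.10 × 10⁻⁴ s⁻¹)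
    2 L → J (k = 0.00130 M⁻¹ s⁻¹)

In the flask, the logarithm of the pool goes from 0.487 to 0.938 under noon, twice over. A neighbouring flask, otherwise charged the same, has a quarter of the L. At 20.0 h its L stands at 21.9% of its own charge, which is 1.52 e-folds. The yield per e-fold then gives X of 0.185. That neighbouring flask holds 22.3% of X, more than that.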